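**Plan**

1. Retrosynthesis: remove the fused-lactone methyl (exocyclic methylene, then H2), open the fused lactone at its C–O bond (ring ketone plus acetate arm), cut the azepine at its central C–C bond (metathesis of an N-allyl and a C-allyl group), take the pyrrole apart at both C–N bonds and at C3–C4 (Paal–Knorr on a 1,4-diketone made from a bromoketone), remove the acetate arm (Mukaiyama–Michael), and finally cut the ethyl–CH and methine–CH2 bonds of the carbocycle.
2. Enabling feature: in the six-membered carbocycle the ethyl-bearing CH and the azepine methine are adjacent and trans. They sit between pyrrole C-2 (the N-bound fusion carbon, a former ketone carbon) and the lactone O–CH (a former ketal carbon). This is the C(=O)–CH(allyl)–CH(Et)–C(OMe)2 array of a vicinally difunctionalised 4,4-dimethoxycyclohexenone.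
3. Forward order: carbocycle (all six carbons from 4-methoxyphenol), then pyrrole, then azepine, then fused lactone. The methyl-bearing butyrolactone is made separately from a chiral-pool lactone and joined as a bromoketone.
4. Stereochemistry: the ethyl and methine centres come from a chiral copper catalyst and anti allylation. The acetate-bearing and O-bearing carbons come from equilibration and equatorial hydride attack. The fused-lactone methyl comes from convex-face hydrogenation. The appended lactone comes from (R)-5-(hydroxymethyl)butyrolactone and trans-selective enolate methylation.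

Key step: step 2

Remark 1: the acetate-bearing ring carbon is formed without control in step 3 and is equilibrated in step 11. It is written without a descriptor in 8, 18, 20, 21 and 22, as is the carbon α to the ring ketone in 18, and both epimers are carried forward.
Remark 2: in step 2 the ligand antipode is the one that leads to (5R,6R)-6; the sense is to be confirmed on the mono-ethyl adduct.

**Route**

Step 1
Reactants: 1 4-methoxyphenol
Product: 2 4,4-dimethoxycyclohexa-2,5-dien-1-one
Conditions: PhI(OAc)2 (1.1 equiv), MeOH, 0 °C to rt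
Reagents that add atoms: methanol (CO)
Why: Hypervalent-iodine oxidative dearomatisation, in which the λ3-iodane activates the phenol oxygen and methanol adds para to it to give the isolable quinone monoketal.

Step 2
Reactants: 2 4,4-dimethoxycyclohexa-2,5-dien-1-one; 3 diethylzinc; 4 allyl acetate
Product: 6 (5R,6R)-5-ethyl-4,4-dimethoxy-6-(prop-2-enyl)cyclohex-2-en-1-one, via ethylzinc dienolate 5 (not isolated)
Conditions: Cu(OTf)2 (2 mol %), binaphthol-derived bis(1-phenylethyl)amine phosphoramidite L* (4 mol %), Et2Zn (1.2 equiv), PhMe, −25 °C; then Pd(PPh3)4 (4 mol %), allyl acetate (1.5 equiv), −25 to 0 °C; aq. NH4Cl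
Reagents that add atoms: none
Why: The ethylcopper(I)–phosphoramidite complex binds one of the two homotopic enone arms of the C2v-symmetric dienone and delivers ethyl to its β-carbon by oxidative addition–reductive elimination, leaving the cross-conjugated ethylzinc dienolate 5, whose only nucleophilic carbon is the one next to the new centre. Pd(0) then ionises allyl acetate and the zinc enolate attacks the π-allyl complex on the face anti to the neighbouring ethyl group, which forms the methine–CH2 bond and gives the trans enone 6. The closest known reaction type is the copper/phosphoramidite-catalysed conjugate addition of dialkylzincs to cyclohexadienone monoketals combined with palladium-catalysed allylic trapping of cyclohexenone zinc enolates. No ring is closed. The ethyl-bearing centre (5R) is set by the ligand through selection of the enone face, and the allyl-bearing centre (6R) by 1,2-induction from it. The step needs mono-addition, 1,4- over 1,2-addition and C- over O-allylation; these are secured because the zinc enolate is inert to a second ethyl transfer until quenched, the soft organocopper attacks only the β-carbon, and the soft Pd-allyl electrophile reacts at the enolate carbon.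

Step 3
Reactants: 6 (5R,6R)-5-ethyl-4,4-dimethoxy-6-(prop-2-enyl)cyclohex-2-en-1-one; 7 1-(tert-butyldimethylsilyloxy)-1-methoxyethene
Product: 8 methyl 2-[(4R,5R)-3-(tert-butyldimethylsilyloxy)-5-ethyl-6,6-dimethoxy-4-(prop-2-enyl)cyclohex-2-en-1-yl]acetate (C-1 epimers)
Conditions: 7 (2 equiv), MeCN, 55 °C, no Lewis acid; chromatography on Et3N-treated silica
Reagents that add atoms: none
Why: Uncatalysed Mukaiyama–Michael addition, in which the silyl ketene acetal adds to the β-carbon of the remaining enone and the silyl group moves to oxygen, so that the ketal (which a Lewis acid would ionise toward a phenol) is untouched, the enol ether is fixed at the carbon that becomes pyrrole C-3, and the new centre may form as a mixture because it is equilibrated in step 11.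

Step 4
Reactants: 9 (5R)-5-(hydroxymethyl)oxolan-2-one
Product: 10 (5R)-5-[(tert-butyldimethylsilyloxy)methyl]oxolan-2-one
Conditions: TBSCl, imidazole, DMF, rt
Reagents that add atoms: tert-butyldimethylsilyl chloride (CC(C)(C)[Si](C)(C)Cl)
Why: Standard silylation of the primary alcohol masks the hydroxyl for the enolate chemistry of step 5.

Step 5
Reactants: 10 (5R)-5-[(tert-butyldimethylsilyloxy)methyl]oxolan-2-one
Product: 12 (3S,5R)-5-[(tert-butyldimethylsilyloxy)methyl]-3-methyloxolan-2-one, via lithium enolate 11 (not isolated)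
Conditions: LDA, THF, −78 °C; MeI, −78 °C
Reagents that add atoms: iodomethane (CI)
Why: Lactone enolate alkylation, in which methyl iodide attacks the face anti to the C-5 silyloxymethyl group and so sets the 3,5-trans (3S) methyl centre.

Step 6
Reactants: 12 (3S,5R)-5-[(tert-butyldimethylsilyloxy)methyl]-3-methyloxolan-2-one
Product: 14 (2R,4S)-4-methyl-5-oxooxolane-2-carboxylic acid, via primary alcohol 13 (not isolated)
Conditions: CrO3, H2SO4, H2O, acetone, 0 °C to rt
Reagents that add atoms: water (O)
Why: Jones oxidation, in which the acidic chromic acid medium cleaves the primary silyl ether and oxidises the freed alcohol through the aldehyde hydrate to the acid without touching either lactone stereocentre.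

Step 7
Reactants: 14 (2R,4S)-4-methyl-5-oxooxolane-2-carboxylic acid
Product: 17 (3S,5R)-5-(2-bromoacetyl)-3-methyloxolan-2-one, via acid chloride 15 (not isolated), via diazoketone 16 (not isolated)
Conditions: (COCl)2, cat. DMF, CH2Cl2, 0 °C to rt; evaporate; Me3SiCHN2 (2 equiv), THF–MeCN, 0 °C; then 48 % aq. HBr, 0 °C
Reagents that add atoms: (trimethylsilyl)diazomethane (C[Si](C)(C)C=[N+]=[N-]); hydrogen bromide (Br)
Why: Acylation of the diazomethane reagent by the acid chloride and hydrobromination of the diazoketone (diazoketone chemistry of the Arndt–Eistert type) give the bromomethyl ketone under acidic conditions that do not enolise the α-acyloxy centre.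

Step 8
Reactants: 8 methyl 2-[(4R,5R)-3-(tert-butyldimethylsilyloxy)-5-ethyl-6,6-dimethoxy-4-(prop-2-enyl)cyclohex-2-en-1-yl]acetate (C-1 epimers); 17 (3S,5R)-5-(2-bromoacetyl)-3-methyloxolan-2-one
Product: 18 methyl 2-[(3R,4R)-3-ethyl-2,2-dimethoxy-6-{2-[(2R,4S)-4-methyl-5-oxooxolan-2-yl]-2-oxoethyl}-5-oxo-4-(prop-2-enyl)cyclohexyl]acetate (epimers at C-1 and C-6)
Conditions: 17 (1.5 equiv), fac-Ir(ppy)3 (1 mol %), 2,6-lutidine, degassed MeCN, blue LEDs, rt; aqueous work-up
Reagents that add atoms: none
Why: Visible-light photoredox radical alkylation of a silyl enol ether, in which the excited iridium complex reduces 17 to an electrophilic α-keto radical that adds to the electron-rich enol ether carbon faster than to the terminal alkene, and oxidation of the α-siloxy radical with loss of silyl gives the 1,4-diketone without base, so that neither the allyl-bearing centre nor the α-acyloxy centre is enolised and the new centre is of no consequence.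

Step 9
Reactants: 18 methyl 2-[(3R,4R)-3-ethyl-2,2-dimethoxy-6-{2-[(2R,4S)-4-methyl-5-oxooxolan-2-yl]-2-oxoethyl}-5-oxo-4-(prop-2-enyl)cyclohexyl]acetate (epimers at C-1 and C-6); 19 allylamine
Product: 20 methyl 2-{(6R,7R)-6-ethyl-5,5-dimethoxy-2-[(2R,4S)-4-methyl-5-oxooxolan-2-yl]-1,7-di(prop-2-enyl)-4,5,6,7-tetrahydro-1H-indol-4-yl}acetate (C-4 epimers)
Conditions: allylamine (3 equiv), AcOH (3 equiv), MeOH, 4 Å MS, 50 °C
Reagents that add atoms: none
Why: Paal–Knorr pyrrole synthesis, in which the amine condenses first with the less hindered side-chain ketone and then with the ring ketone and aromatisation drives both dehydrations, while the acetic acid buffer in methanol should keep the dimethyl ketal and the lactones intact and cyclisation should outrun enamine formation toward the allyl-bearing carbon.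

Step 10
Reactants: 20 methyl 2-{(6R,7R)-6-ethyl-5,5-dimethoxy-2-[(2R,4S)-4-methyl-5-oxooxolan-2-yl]-1,7-di(prop-2-enyl)-4,5,6,7-tetrahydro-1H-indol-4-yl}acetate (C-4 epimers)
Product: 21 methyl 2-{(5Z,7aR,8R)-8-ethyl-9,9-dimethoxy-2-[(2R,4S)-4-methyl-5-oxooxolan-2-yl]-4,7,7a,8,9,10-hexahydroazepino[3,2,1-hi]indol-10-yl}acetate (C-10 epimers)
Conditions: (H2IMes)(PCy3)Cl2Ru=CHPh (5 mol %), CH2Cl2 (5 mM), 40 °C
Reagents that add atoms: none
Why: Ring-closing metathesis of the N-allyl and C-allyl groups closes the seven-membered (Z)-cycloalkene with loss of ethene, a closure well known for pyrrole- and indole-fused azepines.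

Step 11
Reactants: 21 methyl 2-{(5Z,7aR,8R)-8-ethyl-9,9-dimethoxy-2-[(2R,4S)-4-methyl-5-oxooxolan-2-yl]-4,7,7a,8,9,10-hexahydroazepino[3,2,1-hi]indol-10-yl}acetate (C-10 epimers)
Product: 23 methyl 2-{(5Z,7aR,8R,10S)-8-ethyl-2-[(2R,4S)-4-methyl-5-oxooxolan-2-yl]-9-oxo-4,7,7a,8,9,10-hexahydroazepino[3,2,1-hi]indol-10-yl}acetate, via ketone epimer mixture 22 (not isolated)
Conditions: PPTS (0.3 equiv), acetone–H2O (9:1), 45 °C; then DBU (0.3 equiv), CH2Cl2, rt, under argon
Reagents that add atoms: water (O)
Why: Acid-catalysed ketal hydrolysis followed by base equilibration, in which the proton α to both the new ketone and the pyrrole exchanges readily so that the acetate arm should settle equatorial and cis to the equatorial ethyl group (10S), while the ethyl centre already holds its trans relation to the locked azepine methine and the lactone α-proton is too weakly acidic for DBU.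

Step 12
Reactants: 23 methyl 2-{(5Z,7aR,8R,10S)-8-ethyl-2-[(2R,4S)-4-methyl-5-oxooxolan-2-yl]-9-oxo-4,7,7a,8,9,10-hexahydroazepino[3,2,1-hi]indol-10-yl}acetate
Product: 25 2-{(5Z,7aR,8R,9R,10S)-8-ethyl-9-hydroxy-2-[(2R,4S)-4-methyl-5-oxooxolan-2-yl]-4,7,7a,8,9,10-hexahydroazepino[3,2,1-hi]indol-10-yl}acetic acid 9-lactone (cis-fused), via cis-hydroxy ester 24 (not isolated)
Conditions: L-Selectride (1.3 equiv), THF, −78 °C; aq. NH4Cl; PPTS (cat.), PhMe, 40 °C
Reagents that add atoms: none
Why: Hindered-hydride reduction, in which L-Selectride approaches the ketone flanked by two equatorial substituents along the equatorial trajectory to give the axial alcohol cis to both the ethyl group and the acetate arm (9R), which then closes the cis-fused γ-lactone by acyl substitution on the methyl ester.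

Step 13
Reactants: 25 2-{(5Z,7aR,8R,9R,10S)-8-ethyl-9-hydroxy-2-[(2R,4S)-4-methyl-5-oxooxolan-2-yl]-4,7,7a,8,9,10-hexahydroazepino[3,2,1-hi]indol-10-yl}acetic acid 9-lactone (cis-fused)
Product: 29 α-methylene derivative of 25 (exocyclic CH2 on the fused-lactone α-carbon), via lithium enolate 26 (not isolated), via Mannich base 27 (not isolated), via methiodide 28 (not isolated)
Conditions: LDA (1.05 equiv), THF, −78 °C; CH2=NMe2+ I−, −78 to 0 °C; MeI, MeOH, rt; aq. NaHCO3, CH2Cl2, rt
Reagents that add atoms: N,N-dimethylmethyleneiminium iodide (C=[N+](C)C.[I-])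
Why: α-Methylenation through a Mannich base, in which kinetic deprotonation takes the exposed convex-face proton of the fused-lactone CH2 in preference to the tertiary α-proton of the appended lactone (shielded by the cis pyrrole substituent), and aminomethylation, quaternisation and E1cB elimination then give the exocyclic methylene.

Step 14
Reactants: 29 α-methylene derivative of 25 (exocyclic CH2 on the fused-lactone α-carbon)
Product: 30 CNP0232452.1
Conditions: H2 (1 atm), RhCl(PPh3)3 (10 mol %), PhH–EtOH, rt
Reagents that add atoms: none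
Why: Homogeneous hydrogenation, in which hydrogen adds to the exocyclic methylene from the convex face of the cis-fused bicyclic lactone and so places the new methyl on the concave face (S, cis to the carbocycle), while the same catalyst saturates the cis azepine alkene without hydrogenolysis of the pyrrolylcarbinyl C–O bond or reduction of the pyrrole.

**Compound list**

1 | 4-methoxyphenol | COc1ccc(O)cc1 | starting material
2 | 4,4-dimethoxycyclohexa-2,5-dien-1-one | COC1(OC)C=CC(=O)C=C1 | intermediate
3 | diethylzinc | CC[Zn]CC | starting material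
4 | allyl acetate | CC(=O)OCC=C | starting material
5 | ethylzinc (3R)-3-ethyl-4,4-dimethoxycyclohexa-1,5-dien-1-olate | CC[C@H]1C(OC)(OC)C=CC(O[Zn]CC)=C1 | intermediate (not isolated)
6 | (5R,6R)-5-ethyl-4,4-dimethoxy-6-(prop-2-enyl)cyclohex-2-en-1-one (ethyl and allyl trans) | CC[C@H]1C(OC)(OC)C=CC(=O)[C@@H]1CC=C | intermediate
7 | 1-(tert-butyldimethylsilyloxy)-1-methoxyethene | C=C(OC)O[Si](C)(C)C(C)(C)C | starting material
8 | methyl 2-[(4R,5R)-3-(tert-butyldimethylsilyloxy)-5-ethyl-6,6-dimethoxy-4-(prop-2-enyl)cyclohex-2-en-1-yl]acetate (C-1 epimers) | CC[C@H]1C(OC)(OC)C(CC(=O)OC)C=C(O[Si](C)(C)C(C)(C)C)[C@@H]1CC=C | intermediate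
9 | (5R)-5-(hydroxymethyl)oxolan-2-one | OC[C@H]1CCC(=O)O1 | starting material
10 | (5R)-5-[(tert-butyldimethylsilyloxy)methyl]oxolan-2-one | CC(C)(C)[Si](C)(C)OC[C@H]1CCC(=O)O1 | intermediate
11 | lithium enolate of 10 | [Li+].[O-]C1=CC[C@H](CO[Si](C)(C)C(C)(C)C)O1 | intermediate (not isolated)
12 | (3S,5R)-5-[(tert-butyldimethylsilyloxy)methyl]-3-methyloxolan-2-one (3,5-trans) | CC(C)(C)[Si](C)(C)OC[C@H]1C[C@H](C)C(=O)O1 | intermediate
13 | (3S,5R)-5-(hydroxymethyl)-3-methyloxolan-2-one | OC[C@H]1C[C@H](C)C(=O)O1 | intermediate (not isolated)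
14 | (2R,4S)-4-methyl-5-oxooxolane-2-carboxylic acid | OC(=O)[C@H]1C[C@H](C)C(=O)O1 | intermediate
15 | (2R,4S)-4-methyl-5-oxooxolane-2-carbonyl chloride | ClC(=O)[C@H]1C[C@H](C)C(=O)O1 | intermediate (not isolated)
16 | (3S,5R)-5-(2-diazoacetyl)-3-methyloxolan-2-one | [N-]=[N+]=CC(=O)[C@H]1C[C@H](C)C(=O)O1 | intermediate (not isolated)
17 | (3S,5R)-5-(2-bromoacetyl)-3-methyloxolan-2-one | BrCC(=O)[C@H]1C[C@H](C)C(=O)O1 | intermediate
18 | methyl 2-[(3R,4R)-3-ethyl-2,2-dimethoxy-6-{2-[(2R,4S)-4-methyl-5-oxooxolan-2-yl]-2-oxoethyl}-5-oxo-4-(prop-2-enyl)cyclohexyl]acetate (epimers at C-1 and C-6) | CC[C@H]1C(OC)(OC)C(CC(=O)OC)C(CC(=O)[C@H]2C[C@H](C)C(=O)O2)C(=O)[C@@H]1CC=C | intermediate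
19 | allylamine (prop-2-en-1-amine) | C=CCN | starting material
20 | methyl 2-{(6R,7R)-6-ethyl-5,5-dimethoxy-2-[(2R,4S)-4-methyl-5-oxooxolan-2-yl]-1,7-di(prop-2-enyl)-4,5,6,7-tetrahydro-1H-indol-4-yl}acetate (C-4 epimers) | CC[C@H]1C(OC)(OC)C(CC(=O)OC)c2cc([C@H]3C[C@H](C)C(=O)O3)n(CC=C)c2[C@@H]1CC=C | intermediate
21 | methyl 2-{(5Z,7aR,8R)-8-ethyl-9,9-dimethoxy-2-[(2R,4S)-4-methyl-5-oxooxolan-2-yl]-4,7,7a,8,9,10-hexahydroazepino[3,2,1-hi]indol-10-yl}acetate (C-10 epimers; N and C-7a bridged by CH2–CH=CH–CH2) | CC[C@H]1C(OC)(OC)C(CC(=O)OC)c2cc([C@H]3C[C@H](C)C(=O)O3)n3c2[C@@H]1C/C=C\C3 | intermediate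
22 | 9-oxo analogue of 21 as C-10 epimer mixture | CC[C@H]1C(=O)C(CC(=O)OC)c2cc([C@H]3C[C@H](C)C(=O)O3)n3c2[C@@H]1C/C=C\C3 | intermediate (not isolated)
23 | methyl 2-{(5Z,7aR,8R,10S)-8-ethyl-2-[(2R,4S)-4-methyl-5-oxooxolan-2-yl]-9-oxo-4,7,7a,8,9,10-hexahydroazepino[3,2,1-hi]indol-10-yl}acetate (ethyl and acetate arm cis; ethyl and azepine CH2 trans) | CC[C@H]1C(=O)[C@@H](CC(=O)OC)c2cc([C@H]3C[C@H](C)C(=O)O3)n3c2[C@@H]1C/C=C\C3 | intermediate
24 | methyl 2-{(5Z,7aR,8R,9R,10S)-8-ethyl-9-hydroxy-2-[(2R,4S)-4-methyl-5-oxooxolan-2-yl]-4,7,7a,8,9,10-hexahydroazepino[3,2,1-hi]indol-10-yl}acetate (OH cis to ethyl and to the acetate arm) | CC[C@H]1[C@@H](O)[C@@H](CC(=O)OC)c2cc([C@H]3C[C@H](C)C(=O)O3)n3c2[C@@H]1C/C=C\C3 | intermediate (not isolated)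
25 | 2-{(5Z,7aR,8R,9R,10S)-8-ethyl-9-hydroxy-2-[(2R,4S)-4-methyl-5-oxooxolan-2-yl]-4,7,7a,8,9,10-hexahydroazepino[3,2,1-hi]indol-10-yl}acetic acid 9-lactone (cis-fused; the target without the fused-lactone methyl and with the azepine alkene) | CC[C@H]1[C@H]2OC(=O)C[C@H]2c2cc([C@H]3C[C@H](C)C(=O)O3)n3c2[C@@H]1C/C=C\C3 | intermediate
26 | lithium enolate of the fused lactone of 25 | CC[C@H]1[C@H]2OC([O-])=C[C@H]2c2cc([C@H]3C[C@H](C)C(=O)O3)n3c2[C@@H]1C/C=C\C3.[Li+] | intermediate (not isolated)
27 | 25 carrying CH2NMe2 on the fused-lactone α-carbon (convex face) | CC[C@H]1[C@H]2OC(=O)[C@H](CN(C)C)[C@H]2c2cc([C@H]3C[C@H](C)C(=O)O3)n3c2[C@@H]1C/C=C\C3 | intermediate (not isolated)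
28 | trimethylammonium iodide derived from 27 | CC[C@H]1[C@H]2OC(=O)[C@H](C[N+](C)(C)C)[C@H]2c2cc([C@H]3C[C@H](C)C(=O)O3)n3c2[C@@H]1C/C=C\C3.[I-] | intermediate (not isolated)
29 | α-methylene derivative of 25 (exocyclic CH2 on the fused-lactone α-carbon) | CC[C@H]1[C@H]2OC(=O)C(=C)[C@H]2c2cc([C@H]3C[C@H](C)C(=O)O3)n3c2[C@@H]1C/C=C\C3 | intermediate
30 | CNP0232452.1 (ethyl-CH R, O–CH R, ring-fusion CH S, fused-lactone CH(Me) S, azepine methine R, pyrrolyl O–CH R, its CH(Me) S) | CC[C@H]1[C@H]2OC(=O)[C@@H](C)[C@H]2c2cc([C@H]3C[C@H](C)C(=O)O3)n3c2[C@@H]1CCCC3 | target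

**Totals**

Total steps: 14. Longest linear sequence: 11 steps (9 to 30, steps 4–14). The other branch (1 to 30) has 10 steps.

**Steps most likely to fail**

Step 8. The α-keto radical may be reduced to the methyl ketone, or add to the terminal alkene, before it reaches the hindered enol ether carbon, so conversion to the diketone may stall. The fallback replaces the radical by two-electron carbenoid chemistry. It sets out from 8 and from the diazoketone 16, which is isolated by leaving out the HBr quench of step 7. Slow addition of 16 to 8 with Cu(acac)2 in benzene at 80 °C should give the 2-siloxycyclopropyl ketone F1. Buffered fluoride (TBAF, AcOH, THF, 0 °C) should then open this donor–acceptor cyclopropane to the 1,4-diketone, and the route is rejoined at 18.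

Step 13. LDA may also deprotonate the methyl-bearing lactone, which would cause epimerisation or aminomethylation at that carbon. The fallback uses a carboxylation that is productive only where two α-hydrogens are present. It sets out from 25. Methyl magnesium carbonate in DMF at 120 °C should give the α-carboxy lactone F2, because the chelated magnesium enolate-carboxylate can form only at a CH2. Decarboxylative Mannich methylenation (aq. HCHO, Et2NH, AcOH, NaOAc, rt to 60 °C) then leads back to the route at 29.

Step 3. Addition at the β-carbon next to the quaternary ketal carbon may be too slow without a Lewis acid, and forcing it with one would ionise the ketal, with loss of methanol and aromatisation. The fallback uses a soft carbanion under basic conditions. It sets out from 6. Dimethyl malonate with catalytic NaOMe in MeOH should give the malonate adduct F3. Krapcho demethoxycarbonylation (NaCl, wet DMSO, 150 °C) gives the keto ester F4. Kinetic enolisation on the CH2 side (LDA, THF, −78 °C) and O-silylation (TBSCl, HMPA) return the route to 8.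

**Further compounds**

F1 | step 8 | 2-siloxycyclopropyl ketone: cyclopropane formed from the enol ether C=C of 8 and the carbene carbon of 16, carrying OTBS on the ring-fusion carbon and the (2R,4S)-4-methyl-5-oxooxolane-2-carbonyl group on the new carbon | CC[C@H]1C(OC)(OC)C(CC(=O)OC)C2C(C(=O)[C@H]3C[C@H](C)C(=O)O3)C2(O[Si](C)(C)C(C)(C)C)[C@@H]1CC=C
F2 | step 13 | α-carboxy lactone: 25 carrying CO2H on the fused-lactone α-carbon | CC[C@H]1[C@H]2OC(=O)C(C(=O)O)[C@H]2c2cc([C@H]3C[C@H](C)C(=O)O3)n3c2[C@@H]1C/C=C\C3
F3 | step 3 | dimethyl 2-[(3R,4R)-3-ethyl-2,2-dimethoxy-5-oxo-4-(prop-2-enyl)cyclohexyl]propanedioate (C-1 epimers) | CC[C@H]1C(OC)(OC)C(C(C(=O)OC)C(=O)OC)CC(=O)[C@@H]1CC=C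
F4 | step 3 | methyl 2-[(3R,4R)-3-ethyl-2,2-dimethoxy-5-oxo-4-(prop-2-enyl)cyclohexyl]acetate (C-1 epimers) | CC[C@H]1C(OC)(OC)C(CC(=O)OC)CC(=O)[C@@H]1CC=C
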